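Substrate must be left over in both flasks, because you charge 0.308 M of partner against 0.560 M of the two substrates together, so the end reading tells you how the part of the partner that reached product was divided between the two hands.

    free catalyst + left-handed substrate ⇌ catalyst intermediate A (K1 = 6.36 /M, k1 = 242 /M/h, Ea1 = 51.0 kJ/mol, ΔH1 = −57.0 kJ/mol)
    free catalyst + right-handed substrate ⇌ catalyst intermediate B (K2 = 25 /M, k2 = 4600 /M/h, Ea2 = 60.0 kJ/mol, ΔH2 = 24.0 kJ/mol)
    partner + catalyst intermediate A → free catalyst + left-handed product (k3 = 36.5 /M/h, Ea3 = 73.0 kJ/mol)
    partner + catalyst intermediate B → free catalyst + right-handed product (k4 = 17.4 /M/h, Ea4 = 66.0 kJ/mol)
    partner + protic impurity → quenched reagent (k5 = 0.296 /M/h, Ea5 = 72.0 kJ/mol)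
    (constants at 35 °C)

| flask | left-handed substrate | partner | protic impurity | free catalyst | right-handed substrate | temperature | time |
|---|---|---|---|---|---|---|---|
| teal | 0.28 M | 0.308 M | 0.280 M | 1.3 mM | 0.28 M | 55 °C | 4.0 d |
| green | 0.28 M | 0.308 M | 0.280 M | 1.3 mM | 0.28 M | 35 °C | 4.0 d |

- free catalyst is single-handed; left-handed substrate and right-handed substrate are mirror images of each other, charged as a racemate, each of them at the stated concentration
- all constants are for 35 °C and move with temperature by the activation energies and enthalpies

1. which flask leads in share of left-handed product in all that became left-handed product or right-handed product ("all alike" within 1.5 percentage points) (teal / green / all alike)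
2. share of left-handed product in all that became left-handed product or right-handed product, teal
3. share of left-handed product in all that became left-handed product or right-handed product, green

First ask whether a bound substrate waits for the partner. In green at the start, catalyst intermediate A returns to free catalyst and substrate at 38.1 /h and goes on to product at 11.2 /h, while catalyst intermediate B returns at 184 /h and goes on at 5.36 /h, so both lean towards the end where binding stays in balance, A less firmly.

I solve the two ends and join them. When going on is much slower than falling back, equal substrates give left-handed and right-handed product in the ratio s, the selectivity factor: rate constant of going on times binding constant, left-handed over right-handed, 0.534 at 35 °C. The left-handed share is then s divided by one plus s, or 34.8%. When going on is much faster, the ratio is just that of the binding rate constants, 0.0526. Joining the ends at the full partner charge gives a ratio of 0.424, a share of 29.8%, and as the partner falls the share climbs towards the first end, so I expect green between these two figures.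

Next ask what warming does. Going-on activation energy plus binding enthalpy, left-handed minus right-handed, comes to −74.0 kJ/mol, so at 55 °C in teal s drops to 0.0918, a share of 8.41%.

Last, ask whether the substrates drift apart enough to matter. Even with all catalyst held as the faster intermediate, the partner's catalytic loss in green at the start is 0.0475 /h, less than the 0.0829 /h it then loses to protic impurity, and the activation energies of those two steps differ by 1.00 kJ/mol. So I allow a small upward drift and put green ahead by far more than the margin.

The forecast names green as leader, with 9.2% in teal and 33% in green, because “warming widens that gap because the two binding enthalpies have opposite signs”.

The simulation gives green the lead, with 9.53% in teal and 34.2% in green. Both flasks have effectively come to rest. Teal's partner reads 0% at 2.00 d. After 40.0 d, teal's share reads 9.53%. Green still holds 0.51% of its partner at 4.00 d. After 40.0 d, green's partner reads 0% and its share reads 34.2%. A flask like green kept at 50 °C has s down to 0.140, a share of 12.3%, and it stops at 13.5%.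

All constants belong to no real substance; the run is a simulation.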